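A direct plan would build each resorcylate ring separately from an enone and dimethyl malonate (annulation, then halogen-mediated aromatisation). It would benzylate and saponify the ester of ring A (the pentyl-bearing acyl ring), methyl 2,4-dihydroxy-6-pentylbenzoate A1, to 2,4-bis(benzyloxy)-6-pentylbenzoic acid A2. It would re-esterify ring B (the propyl-bearing salicylic acid ring) through 2,4-dihydroxy-6-propylbenzoic acid A3, and would then couple acid with phenol and hydrogenolyse. Its weakest steps would be:
- the saponification of the di-ortho-substituted ester, which would need hot concentrated hydroxide;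
- the esterification of the equally hindered A2 with a phenol bearing two free hydroxyl groups, which would be slow and only marginally site-selective;
- the protection and ester-exchange operations around A2 and the decarboxylation-prone A3, which would add about five steps and no skeletal bond.

The route would cut the depside through ring A instead of between two finished arenes. It exploits the fact that the ester carbonyl is the terminus of a tetraketide chain whose alternate oxygens become 2-OH and 4-OH of ring A. An acylketene stored as a diketo-dioxinone would be captured by the 4-OH of a ring B ester, and the resulting aryl 3,5,7-trioxododecanoate would fold by aldol closure of the C1–C6 bond of ring A. One operation would make the C(=O)–O bond and ring A with its phenols free, so acid activation, ester saponification, phenol protection and oxidative aromatisation have no counterpart. Ring B would arise by the same folding, its trapping alcohol being the only protecting group.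

Key step: step 5

Remark: the target is achiral, and the two Weinreb amides (N-methoxy-N-methylbutanamide and N-methoxy-N-methylhexanamide) are assumed to be catalogue compounds.

Step 1
Reactants: 1 2,2,6-trimethyl-4H-1,3-dioxin-4-one; 2 acetyl chloride
Product: 3 2,2-dimethyl-6-(2-oxopropyl)-4H-1,3-dioxin-4-one
Conditions: 1 (2.0 equiv), LiN(SiMe3)2 (2.0 equiv), THF, −78 °C, 1 h; then 2 (1.0 equiv), −78 to −20 °C, 2 h; 1 M HCl
Reagents that add atoms: none
Why: Claisen-type C-acylation, in which LiN(SiMe3)2 removes a proton from the 6-methyl group to give the lithium dienolate, this is acylated at its exocyclic γ-carbon by the acid chloride, and the second equivalent of dienolate takes up the more acidic proton of 3 and so prevents a second acylation.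

Step 2
Reactants: 3 2,2-dimethyl-6-(2-oxopropyl)-4H-1,3-dioxin-4-one; 4 N-methoxy-N-methylbutanamide
Product: 5 6-(2,4-dioxoheptyl)-2,2-dimethyl-4H-1,3-dioxin-4-one
Conditions: LiN(i-Pr)2 (2.1 equiv), THF, −78 °C, 1 h; then 4 (0.9 equiv), −78 to −30 °C, 2 h; 1 M HCl
Reagents that add atoms: none
Why: Dianion Claisen condensation in the manner of the Weinreb ketone synthesis, in which LiN(i-Pr)2 removes first the doubly activated ring-CH2 proton and then a proton of the terminal methyl group, the terminal and more basic carbanion adds to amide 4, and the chelated tetrahedral adduct releases the 1,3-diketone only on acidic work-up, so that over-addition cannot occur.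

Step 3
Reactants: 5 6-(2,4-dioxoheptyl)-2,2-dimethyl-4H-1,3-dioxin-4-one
Product: 9 prop-2-en-1-yl 2,4-dihydroxy-6-propylbenzoate, via acylketene 6 (not isolated), via triketo ester 7 (not isolated), via aldol adduct 8 (not isolated)
Conditions: allyl alcohol (5 equiv), PhMe, 110 °C (sealed tube), 2 h; evaporate; then Et3N (2 equiv), dry CH2Cl2, rt, 12 h; 1 M HCl wash
Reagents that add atoms: allyl alcohol (prop-2-en-1-ol), C=CCO
Why: Thermal retro-hetero-Diels–Alder loss of acetone should give acylketene 6, the alcohol adds to it to give triketo ester 7, and amine-mediated intramolecular aldol addition of C-2 to the C-7 ketone followed by dehydration (biomimetic polyketide cycloaromatisation) should give the resorcylate, the two uncontrolled stereocentres of 8 being erased on aromatisation.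

Step 4
Reactants: 3 2,2-dimethyl-6-(2-oxopropyl)-4H-1,3-dioxin-4-one; 10 N-methoxy-N-methylhexanamide
Product: 11 6-(2,4-dioxononyl)-2,2-dimethyl-4H-1,3-dioxin-4-one
Conditions: LiN(i-Pr)2 (2.1 equiv), THF, −78 °C, 1 h; then 10 (0.9 equiv), −78 to −30 °C, 2 h; 1 M HCl
Reagents that add atoms: none
Why: The same dianion Claisen condensation as in step 2, now with the hexanoyl Weinreb amide, and no stereocentre is formed.

Step 5
Reactants: 11 6-(2,4-dioxononyl)-2,2-dimethyl-4H-1,3-dioxin-4-one; 9 prop-2-en-1-yl 2,4-dihydroxy-6-propylbenzoate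
Product: 15 prop-2-en-1-yl 4-[(2,4-dihydroxy-6-pentylbenzoyl)oxy]-2-hydroxy-6-propylbenzoate, via acylketene 12 (not isolated), via triketo aryl ester 13 (not isolated), via aldol adduct 14 (not isolated)
Conditions: 9 (1.2 equiv), dry PhMe (0.05 M), 110 °C, slow addition of 11, 2 h; cool; then Et3N (2 equiv), dry CH2Cl2, 0 °C to rt, 6 h; 1 M HCl wash
Reagents that add atoms: none
Why: Heating 11 should cause retro-hetero-Diels–Alder extrusion of acetone to acylketene 12, which adds the phenolic 4-OH of 9 across its C=C=O unit to give aryl 3,5,7-trioxododecanoate 13, so that the depside C(=O)–O bond is made without a hindered benzoic acid ever being activated. Triethylamine then enolises the C-2 methylene between the ester and the C-3 ketone, and its 6-(enolexo)-exo-trig aldol addition to the C-7 ketone closes ring A as 14, whose dehydration and enolisation are driven by aromatisation. The closest known reaction type is the thermolysis of diketo-dioxinones in the presence of alcohols followed by aldol cycloaromatisation to resorcylate esters, together with the acetoacetylation of phenols by dioxinones. No stereocentre remains, since the two of 14 form without control and are erased on dehydration. Site selectivity between the two hydroxyl groups of 9 rests on the 2-OH being tied in a hydrogen bond to the flanking ester carbonyl, and the choice of C-2 over C-8 as aldol donor rests on the far higher acidity of the doubly activated methylene. The step also needs the aldol closure to outrun loss of the ring-B aryloxide from 13 (lactonisation to a 4-hydroxy-2-pyrone or Claisen closure to an acylphloroglucinol), which is why the base is a mild amine at room temperature and neither alkoxide, alcohol nor water is present.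

Step 6
Reactants: 15 prop-2-en-1-yl 4-[(2,4-dihydroxy-6-pentylbenzoyl)oxy]-2-hydroxy-6-propylbenzoate
Product: 16 4-[(2,4-dihydroxy-6-pentylbenzoyl)oxy]-2-hydroxy-6-propylbenzoic acid
Conditions: Pd(PPh3)4 (5 mol %), N-methylaniline (3 equiv), THF, rt, 1 h; 1 M HCl wash
Reagents that add atoms: none
Why: Tsuji–Trost deallylation, in which zerovalent palladium ionises the allyl ester to a π-allyl complex and the carboxylate and the soft, weakly basic amine takes up the allyl group, so that the aryl ester link, the free phenols and the decarboxylation-prone salicylic acid unit meet neither hydroxide nor acid nor heat.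

Compound list

1 | 2,2,6-trimethyl-4H-1,3-dioxin-4-one | CC1=CC(=O)OC(C)(C)O1 | starting material
2 | acetyl chloride | CC(=O)Cl | starting material
3 | 2,2-dimethyl-6-(2-oxopropyl)-4H-1,3-dioxin-4-one | CC(=O)CC1=CC(=O)OC(C)(C)O1 | intermediate
4 | N-methoxy-N-methylbutanamide | CCCC(=O)N(C)OC | starting material
5 | 6-(2,4-dioxoheptyl)-2,2-dimethyl-4H-1,3-dioxin-4-one | CCCC(=O)CC(=O)CC1=CC(=O)OC(C)(C)O1 | intermediate
6 | 3,5,7-trioxodec-1-en-1-one (acylketene) | CCCC(=O)CC(=O)CC(=O)C=C=O | intermediate
7 | prop-2-en-1-yl 3,5,7-trioxodecanoate (drawn as the triketo tautomer) | CCCC(=O)CC(=O)CC(=O)CC(=O)OCC=C | intermediate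
8 | prop-2-en-1-yl 2-hydroxy-4,6-dioxo-2-propylcyclohexane-1-carboxylate (mixture of stereoisomers) | CCCC1(O)CC(=O)CC(=O)C1C(=O)OCC=C | intermediate
9 | prop-2-en-1-yl 2,4-dihydroxy-6-propylbenzoate | CCCc1cc(O)cc(O)c1C(=O)OCC=C | intermediate
10 | N-methoxy-N-methylhexanamide | CCCCCC(=O)N(C)OC | starting material
11 | 6-(2,4-dioxononyl)-2,2-dimethyl-4H-1,3-dioxin-4-one | CCCCCC(=O)CC(=O)CC1=CC(=O)OC(C)(C)O1 | intermediate
12 | 3,5,7-trioxododec-1-en-1-one (acylketene) | CCCCCC(=O)CC(=O)CC(=O)C=C=O | intermediate
13 | prop-2-en-1-yl 2-hydroxy-6-propyl-4-[(3,5,7-trioxododecanoyl)oxy]benzoate (drawn as the triketo tautomer) | CCCCCC(=O)CC(=O)CC(=O)CC(=O)Oc1cc(O)c(C(=O)OCC=C)c(CCC)c1 | intermediate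
14 | prop-2-en-1-yl 2-hydroxy-4-[(2-hydroxy-4,6-dioxo-2-pentylcyclohexane-1-carbonyl)oxy]-6-propylbenzoate (mixture of stereoisomers) | CCCCCC1(O)CC(=O)CC(=O)C1C(=O)Oc1cc(O)c(C(=O)OCC=C)c(CCC)c1 | intermediate
15 | prop-2-en-1-yl 4-[(2,4-dihydroxy-6-pentylbenzoyl)oxy]-2-hydroxy-6-propylbenzoate | CCCCCc1cc(O)cc(O)c1C(=O)Oc1cc(O)c(C(=O)OCC=C)c(CCC)c1 | intermediate
16 | 4-[(2,4-dihydroxy-6-pentylbenzoyl)oxy]-2-hydroxy-6-propylbenzoic acid (achiral) | CCCCCc1cc(O)cc(O)c1C(=O)Oc1cc(O)c(C(=O)O)c(CCC)c1 | target

Total step count: 6. Longest linear sequence: 5 steps (steps 1, 2, 3, 5, 6).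

Steps most likely to fail

1. Step 5.
 - What may go wrong: in the triketo aryl ester the ring-B aryloxide is a good leaving group, so lactonisation, Claisen-type closure or E1cB return to the ketene may outrun the aldol closure. A second ketene may also acylate the newly formed phenols.
 - Fallback (sets out from 11, comes back at 16): Et3N in CH2Cl2 would cycloaromatise 11 with the dioxinone ring intact to 7-hydroxy-2,2-dimethyl-5-pentyl-4H-1,3-benzodioxin-4-one F1. Allyl bromide and K2CO3 in acetone would give 2,2-dimethyl-5-pentyl-7-(prop-2-en-1-yloxy)-4H-1,3-benzodioxin-4-one F2. KOH in aqueous THF would open it to 2-hydroxy-6-pentyl-4-(prop-2-en-1-yloxy)benzoic acid F3. Esterification of F3 with the 4-OH of 9 through the mixed trifluoroacetic anhydride ((CF3CO)2O, toluene, rt) would give prop-2-en-1-yl 2-hydroxy-4-{[2-hydroxy-6-pentyl-4-(prop-2-en-1-yloxy)benzoyl]oxy}-6-propylbenzoate F4. The conditions of step 6 would then remove both allyl groups to give 16.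

2. Step 4 (step 2 is the same reaction with the shorter amide).
 - What may go wrong: proton transfer from the amide α-CH2 to the dianion, or acylation at the internal carbon, may leave 3 largely unconverted.
 - Fallback (sets out from 1, comes back at 11): the lithium dienolate of 1 would be C-acylated with the 1-acylbenzotriazole of mono-allyl malonate to prop-2-en-1-yl 4-(2,2-dimethyl-4-oxo-4H-1,3-dioxin-6-yl)-3-oxobutanoate F5. C-acylation at its malonate-type carbon with hexanoyl chloride (MgCl2, pyridine, CH2Cl2) would give prop-2-en-1-yl 2-[(2,2-dimethyl-4-oxo-4H-1,3-dioxin-6-yl)acetyl]-3-oxooctanoate F6. Pd(PPh3)4 and morpholine would then bring about deallylation and decarboxylation to 11.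

3. Step 6.
 - What may go wrong: allyl transfer from the π-allyl palladium intermediate to the electron-rich phenols, or aminolysis of the depside link by the scavenger, may erode the last step.
 - Fallback (sets out from 5, comes back at 16): 5 would be heated with benzyl alcohol in place of allyl alcohol and cyclised as in step 3 to benzyl 2,4-dihydroxy-6-propylbenzoate F7. The key step with 11 would then give benzyl 4-[(2,4-dihydroxy-6-pentylbenzoyl)oxy]-2-hydroxy-6-propylbenzoate F8. Hydrogenolysis (H2, palladium on carbon, EtOAc, rt) would give 16.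

Further compounds

F1 | step 5 | 7-hydroxy-2,2-dimethyl-5-pentyl-4H-1,3-benzodioxin-4-one | CCCCCc1cc(O)cc2c1C(=O)OC(C)(C)O2
F2 | step 5 | 2,2-dimethyl-5-pentyl-7-(prop-2-en-1-yloxy)-4H-1,3-benzodioxin-4-one | CCCCCc1cc(OCC=C)cc2c1C(=O)OC(C)(C)O2
F3 | step 5 | 2-hydroxy-6-pentyl-4-(prop-2-en-1-yloxy)benzoic acid | CCCCCc1cc(OCC=C)cc(O)c1C(=O)O
F4 | step 5 | prop-2-en-1-yl 2-hydroxy-4-{[2-hydroxy-6-pentyl-4-(prop-2-en-1-yloxy)benzoyl]oxy}-6-propylbenzoate | CCCCCc1cc(OCC=C)cc(O)c1C(=O)Oc1cc(O)c(C(=O)OCC=C)c(CCC)c1
F5 | step 4 | prop-2-en-1-yl 4-(2,2-dimethyl-4-oxo-4H-1,3-dioxin-6-yl)-3-oxobutanoate | C=CCOC(=O)CC(=O)CC1=CC(=O)OC(C)(C)O1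
F6 | step 4 | prop-2-en-1-yl 2-[(2,2-dimethyl-4-oxo-4H-1,3-dioxin-6-yl)acetyl]-3-oxooctanoate | CCCCCC(=O)C(C(=O)OCC=C)C(=O)CC1=CC(=O)OC(C)(C)O1
F7 | step 6 | benzyl 2,4-dihydroxy-6-propylbenzoate | CCCc1cc(O)cc(O)c1C(=O)OCc1ccccc1
F8 | step 6 | benzyl 4-[(2,4-dihydroxy-6-pentylbenzoyl)oxy]-2-hydroxy-6-propylbenzoate | CCCCCc1cc(O)cc(O)c1C(=O)Oc1cc(O)c(C(=O)OCc2ccccc2)c(CCC)c1
A1 | direct plan | methyl 2,4-dihydroxy-6-pentylbenzoate | CCCCCc1cc(O)cc(O)c1C(=O)OC
A2 | direct plan | 2,4-bis(benzyloxy)-6-pentylbenzoic acid | CCCCCc1cc(OCc2ccccc2)cc(OCc2ccccc2)c1C(=O)O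
A3 | direct plan | 2,4-dihydroxy-6-propylbenzoic acid | CCCc1cc(O)cc(O)c1C(=O)O
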